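The earlier runs and the new flask are calculated for an exercise, noise included.

Decide this row by one count: the radicals the initiator releases by the end, set against the transfer agent charged.

in all of them: substrate 0.050 M (fed, over 50 min)

| run | reagent | transfer agent | initiator | remark | time |
|---|---|---|---|---|---|
| Monday's | 0.065 M | 0.85 mM | 1 mM | run made earlier |  |
| Tuesday's | 0.065 M | 11 mM | 1 mM | run made earlier |  |
| violet | 0.0650 M | 0.600 mM | 1.0 mM |  | 20 h |
| grey | 0.0650 M | 1.20 mM | 1.0 mM |  | 20 h |
| red | 0.0650 M | 2.50 mM | 1.0 mM |  | 20 h |
| blue | 0.0650 M | 5.00 mM | 1.0 mM |  | 20 h |
| teal | 0.0650 M | 10.0 mM | 1.0 mM |  | 20 h |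

| run | time / h | target / % | substrate / % |
|---|---|---|---|
| Monday's | 0.833 | 0.9 | 98.4 |
| Monday's | 1.33 | 1.4 | 97.8 |
| Monday's | 2.00 | 2.8 | 96.9 |
| Monday's | 3.00 | 4.4 | 94.4 |
| Monday's | 4.00 | 9.3 | 88.6 |
| Monday's | 6.00 | 21.6 | 76.0 |
| Monday's | 10.0 | 32.1 | 65.2 |
| Tuesday's | 1.33 | 0.3 | 98.4 |
| Tuesday's | 3.00 | 0.2 | 99.2 |
| Tuesday's | 4.00 | 0.2 | 98.4 |
| Tuesday's | 6.00 | 0.5 | 97.1 |
| Tuesday's | 8.00 | 0.6 | 97.1 |
| Tuesday's | 10.0 | 0.9 | 96.8 |

(scatter of a reading: 0.5 percentage points)

- in percentages every species weighs as the substrate in it: one ended chains counts as two
- steps that have been proposed: initiator -> 2 initiating radical; substrate + initiating radical -> capped initiator + first chain carrier; reagent + first chain carrier -> target + second chain carrier; substrate + second chain carrier -> released group + first chain carrier; transfer agent + first chain carrier -> side product + idle radical; 2 idle radical -> ended radicals; 2 first chain carrier -> ended chains; 2 reagent -> homo dimer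
- "hardly changes" means that all values lie within two and a half points (for a concentration: within two and a half percent of the largest)

- amount of target at the end, in percent of the substrate charged for violet, grey, red, blue, teal, in this order
- the course of these numbers from the first flask to the last (rises, then falls / falls, then rises / falls all the way / rises all the way / hardly changes)

Read the clock from Monday's run. Between 3.00 h and 4.00 h target climbs from 4.4% to 9.3%, so take the lag (the induction period) as ending near 3.50 h. In Tuesday's run, with 11 mM of transfer agent, target still reads 0.9% at 10.0 h. Assume that each initiator gives two radicals and that each radical costs one transfer agent. Monday's lag then used 42.5% of the initiator charge, which reads as a first-order constant of 0.158 /h and a half-life of 4.38 h. Count the half-lives: 20 h holds 4.56 of them, so 95.8% of the initiator has passed. That gives the radical budget, the radicals released by the end, of 1.92 mM.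

Now turn the question round. For the row to hardly change, the charges of transfer agent would have to lie on one side of the budget. But grey's 1.20 mM lies below it, and red's 2.50 mM lies above it, above even the 2.00 mM that the full initiator charge can give. As fractions, the budget covers 160% of grey's charge and 76.8% of red's. For a rise, more transfer agent would have to give more target, yet at 10.0 h Monday's run reads 32.1% against 0.9% in Tuesday's. So I expect violet's lag to end near 2.26 h, grey's later, near 5.80 h, and red, blue and teal to stay in the lag at a level near Tuesday's. My count gives this order, not amounts. The forecast gives 47%, 24%, 5%, 2%, 1%, and falls all the way, on the ground, said of the transfer agent, that “target forms quickly only after it is gone”.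

The flasks give 46.8%, 27.2%, 1.85%, 0.719%, 0.331%: falls all the way. From grey to red, target drops from 27.2% to 1.85%, while the transfer agent left goes from 0% to 24%.

    initiator → 2 initiating radical (k = 0.00250 /min)
    substrate + initiating radical → capped initiator + first chain carrier (k = 5.20 × 10⁵ /M/s)
    reagent + first chain carrier → target + second chain carrier (k = 12000 /M/s)
    substrate + second chain carrier → released group + first chain carrier (k = 30000 /M/s)
    transfer agent + first chain carrier → side product + idle radical (kL = 4.20 × 10⁵ /M/s)
    2 idle radical → ended radicals (k = 5.00 × 10⁷ /M/s)
    2 first chain carrier → ended chains (k = 1.20 × 10⁹ /M/s)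
    2 reagent → homo dimer (k = 0.0480 /M/min)

Set the budget against teal's charge: it takes 19.2% and leaves 80.8%, and teal holds 81% of its transfer agent at 20.0 h.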